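## Structural features

The target is a depside. Ring A is a 3-chloro-2-hydroxy-4-methoxy-6-pentylbenzoyl unit, ring B is a 2-hydroxy-6-pentylbenzoic acid, and the only link is the ester from the ring A carbonyl to O4 of ring B. Each ring carries one unbranched pentyl chain and there is no stereocenter, so no configuration has to be set or preserved. Ring A keeps a single hydrogen (C5–H); its chlorine sits at C3 between the C2 hydroxyl and the C4 methoxy group, and its carbonyl carbon is flanked by the C6 pentyl group and the C2 oxygen, which makes it hindered. The fragile points are the aryl ester (nucleophiles, strong base), the salicylic acid of ring B (decarboxylation on heating, above all in acid), the aryl chloride (hydrogenolysis, low-valent metals) and the free phenols (oxidants). The real difficulty is positional, not skeletal: chlorine at C3 and not C5 of ring A, methyl on O4 and not O2 of ring A, the acyl group on O4 and not O2 of ring B, and an ester formed at a crowded carbonyl that must survive all later steps. The key step uses the arrangement C6(pentyl)–C1(CO2H)–C2(OH) of ring B: the C2 hydroxyl is ortho to the carboxyl and the other ortho carbon is blocked, so the C2–O bond can be made last by carboxylate-directed oxidation of the one remaining ortho C–H.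

## Logic of the disconnections

The first cut is the acetal C–O bond on O2 of ring A, which takes 17 back to 16. This oxygen would otherwise be the only free, acidic and oxidisable phenol of ring A during acyl activation, organozinc coupling and aerobic palladium catalysis. The gain is a single masking group for the whole sequence. The demand is a final hydrolysis mild enough to spare the aryl ester and the salicylic acid; the neighbouring carbonyl should make that acetal labile enough.

The second cut is the C2–O bond of ring B, which takes 16 back to 15. It is made there because C2 is ortho to the carboxyl while C6 carries the pentyl group, so a carboxylate-bound metal can reach only one C–H. The gain is that ring B becomes a benzoic acid with one phenolic oxygen, so the two hydroxyls of ring B never have to be told apart. The demand is an oxidation that touches one C–H in the presence of three other aryl C–H bonds, benzylic hydrogens, an aryl ester, an acetal and an aryl chloride.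

The third cut is at the oxidation level of the ring B carboxyl: 15 is traced to the aldehyde 14. A free acid would quench the organozinc reagent and would need its own protecting group, whereas the formyl group tolerates it and activates the ortho C–Br bond. The demand is an aldehyde oxidation that leaves ester, acetal and aryl chloride alone.

The fourth cut is the aryl–alkyl bond between ring B and its pentyl chain, which takes 14 back to 12 and 13. The bromine of 12 already sits where the chain belongs, and 13 is bought. The coupling is placed after the esterification so that the ring A acyl group is the only protection the ring B phenol ever needs, which saves a protection and a deprotection. The demand is a catalyst that inserts into the activated C–Br bond and ignores the hindered, electron-rich C–Cl bond.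

The fifth cut is the ester C(=O)–O bond, which splits 12 into 9 and 10 through the acyl chloride 11. It divides the molecule into two halves of similar size, and 10 has only one hydroxyl. The demand is acylation at a doubly ortho-substituted carbonyl, so 11 must be made under neutral conditions to keep the acetal intact.

The sixth cut returns the ring A carboxyl and its acetal to the hydroxy aldehyde: 9 goes back to 8 and then to 7. The aldehyde is what a formylation delivers and what a chelation-controlled demethylation needs. The demand is an oxidant small enough for a crowded aldehyde.

The seventh cut, read backwards, puts a methyl group on O2, taking 7 to 5 through 6. This makes the two ring A oxygens alike again. The demand on the forward step is removal of one of two methyl ethers; only the one next to the formyl group can chelate a boron Lewis acid.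

The eighth cut is the C1–CHO bond, taking 5 to 3 through 4. Because 3 is symmetric, its two open positions are equivalent and formylation can give one aldehyde only.

The ninth cut is the C–Cl bond, taking 3 to 1 through 2. In 1 the carbon between the two methoxy groups is the one that is lithiated, so chlorine is fixed at the future C3 before C5 can compete. The demand is a clean electrophilic chlorine source for an aryllithium.

## Other disconnections considered

Alternative 1: Ring A is opened at its C1–C6 bond, which gives the ring B aryl ester of a 3,5,7-trioxododecanoic acid, A2. In the forward step a mild base would make the C2 methylene add to the C7 ketone, and dehydration and enolization would give the resorcylate A1.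
- In its favour: the ester exists before its carbonyl becomes doubly ortho-substituted, so the hindered acylation of step 6 is avoided. On this point, and in needing no metal and no heating, it is better than the chosen plan.
- Against it: A1 has neither the chlorine nor the O4 methyl group. Methylation can rely on the chelated O2–H, but electrophilic chlorination would have to choose C3 over C5 of ring A and over the activated positions of ring B. A2 is also an activated aryl ester of a polyketo acid and could lactonize to a hydroxypyranone with loss of the ring B phenoxide, or close by a Claisen-type path.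
- Comparison: both key steps rely on intramolecular geometry and neither creates a stereocenter, so they are equal there. On structure the alternative rebuilds a carbon ring that 1 already supplies. On step economy it needs chlorination, methylation and deprotection after its key step, against one step here, and ring B needs two protecting groups.

Alternative 2: The C3–Cl bond of ring A is cut with ring A held at the cyclohexane-1,3-dione level, as in A4. In the forward step two equivalents of sulfuryl chloride would chlorinate the carbon between the two carbonyls and raise the oxidation level, and loss of hydrogen chloride would give the aromatic chlororesorcylate A3.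
- In its favour: the chlorine position is dictated by the dione. This is equal in certainty to the symmetric lithiation of step 1 and needs no organolithium reagent. Ring B has both oxygens from the start, so no C–H oxidation of the assembled depside is needed; on mechanistic risk at ring B it is better.
- Against it: A3 still needs selective O4 methylation and removal of two benzyl groups, and hydrogenolysis beside an aryl chloride risks loss of chlorine. Sulfuryl chloride could also attack the benzyloxy-activated ring B. A4 is an ester of a β-keto acid and would have to be made by ester exchange rather than by ordinary acylation. The ring B fragment needs O2 and the carboxyl benzylated while O4 stays free, the reverse of its natural reactivity order.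
- Comparison: on step economy it is no shorter and probably longer. The stereocenters of A4 disappear on aromatization, so there is no stereochemical cost on either side.

Alternative 3: The aryl C–O bond between the ester oxygen and C4 of ring B is cut. In the forward step the acid 9 and the boronic acid A6 would be joined by Cu(OTf)2 in a Chan–Lam-type oxidative esterification to give A5.
- In its favour: the carboxylate oxygen is the nucleophile, so the crowding at the ring A carbonyl carbon does not matter; on this point it is better than step 6. The same acid 9 serves. One acid treatment would remove the tert-butyl ester and both acetals, which equals the single final step of the chosen plan.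
- Against it: A6 must be made from A7 by a sterically directed C–H borylation, after A7 itself has been prepared and doubly protected. Copper-mediated esterification is less secure for an electron-poor, ester-bearing boronic acid, where protodeboronation and phenol formation compete. Cu(OTf)2 is Lewis acidic enough to threaten acetals and the tert-butyl ester.
- Comparison: both plans use a C–H functionalization of ring B to place a heteroatom, so they are equal in concept. The alternative does it early on a small fragment, which is the safer place. The chosen plan does it late, without any ring B protecting group and with fewer steps overall.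

Key step: step 9

Remarks: all numbered compounds are achiral except the transient α-chloro ether 4, which is racemic and is hydrolysed in the same flask. Pentylzinc bromide is taken as the commercial solution in THF. The structures of 15 and 16 were checked atom by atom against the target and need no correction.

## Route

Step 1
Reactants: 1 1,3-dimethoxy-5-pentylbenzene (olivetol dimethyl ether)
Product: 3 2-chloro-1,3-dimethoxy-5-pentylbenzene, via 2,6-dimethoxy-4-pentylphenyllithium 2 (not isolated)
Conditions: n-BuLi, THF, 0 °C → rt; C2Cl6, −78 °C → rt
Reagents that add atoms: hexachloroethane, ClC(Cl)(Cl)C(Cl)(Cl)Cl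
Why: Directed ortho metalation: the hydrogen between the two methoxy groups is the most acidic and both oxygens hold the lithium, so 2 forms at that carbon only. Hexachloroethane then transfers chlorine to the aryllithium with loss of tetrachloroethene, which fixes the halogen between the two oxygens before any other substituent is present.

Step 2
Reactants: 3 2-chloro-1,3-dimethoxy-5-pentylbenzene
Product: 5 3-chloro-2,4-dimethoxy-6-pentylbenzaldehyde, via chloro(methoxy)methyl arene 4 (not isolated)
Conditions: Cl2CHOMe, TiCl4, CH2Cl2, −78 → 0 °C; H2O
Reagents that add atoms: dichloromethyl methyl ether, COC(Cl)Cl; water, O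
Why: Rieche formylation (electrophilic aromatic substitution): the two open positions of 3 are equivalent by symmetry, each ortho to one methoxy group and para to the other, so only one aldehyde can form. Water hydrolyses the α-chloro ether 4 on work-up.

Step 3
Reactants: 5 3-chloro-2,4-dimethoxy-6-pentylbenzaldehyde
Product: 7 3-chloro-2-hydroxy-4-methoxy-6-pentylbenzaldehyde, via aryloxydichloroborane 6 (not isolated)
Conditions: BCl3, CH2Cl2, −78 → 0 °C; H2O
Reagents that add atoms: none
Why: Chelation-controlled ether cleavage: BCl3 bridges the formyl oxygen and the neighbouring C2 methoxy oxygen in a six-membered chelate and chloride removes that methyl group as chloromethane. The C4 methoxy group cannot chelate and should stay; water frees the phenol from 6.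

Step 4
Reactants: 7 3-chloro-2-hydroxy-4-methoxy-6-pentylbenzaldehyde
Product: 8 3-chloro-4-methoxy-2-(methoxymethoxy)-6-pentylbenzaldehyde
Conditions: MOMCl, K2CO3, DMF, 0 °C → rt
Reagents that add atoms: chloromethyl methyl ether, COCCl
Why: Williamson-type O-alkylation of the phenoxide by the oxocarbenium-like electrophile. The acetal masks the only acidic and oxidisable hydroxyl of ring A for the acylation, the coupling and the palladium step.

Step 5
Reactants: 8 3-chloro-4-methoxy-2-(methoxymethoxy)-6-pentylbenzaldehyde
Product: 9 3-chloro-4-methoxy-2-(methoxymethoxy)-6-pentylbenzoic acid
Conditions: NaClO2, NaH2PO4, 2-methyl-2-butene, t-BuOH/H2O, rt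
Reagents that add atoms: sodium chlorite, [Na+].[O-]Cl=O
Why: Pinnick oxidation: chlorous acid adds to the aldehyde and fragments to the acid and hypochlorous acid, which 2-methyl-2-butene traps so that C5 of ring A is not chlorinated. The buffer (about pH 4) should leave the acetal intact and the small oxidant tolerates the two ortho substituents.

Step 6
Reactants: 9 3-chloro-4-methoxy-2-(methoxymethoxy)-6-pentylbenzoic acid; 10 2-bromo-4-hydroxybenzaldehyde
Product: 12 3-bromo-4-formylphenyl 3-chloro-4-methoxy-2-(methoxymethoxy)-6-pentylbenzoate, via ring A acid chloride 11 (not isolated)
Conditions: Me2C=C(Cl)NMe2, CH2Cl2, 0 °C → rt; then 10, Et3N, DMAP (cat.), 0 °C → rt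
Reagents that add atoms: none
Why: The α-chloroenamine turns the acid into 11 without releasing hydrogen chloride, so the acetal should survive; the chlorine of 11 leaves again as chloride. Nucleophilic acyl substitution by the phenoxide of 10 then gives the aryl ester, and 10 has a single hydroxyl, so no site selection is needed.

Step 7
Reactants: 12 3-bromo-4-formylphenyl 3-chloro-4-methoxy-2-(methoxymethoxy)-6-pentylbenzoate; 13 pentylzinc bromide
Product: 14 4-formyl-3-pentylphenyl 3-chloro-4-methoxy-2-(methoxymethoxy)-6-pentylbenzoate
Conditions: PdCl2(dppf) (cat.), THF, 50 °C
Reagents that add atoms: none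
Why: Negishi coupling: zerovalent palladium inserts into the C–Br bond activated by the ortho formyl group, and transmetalation and reductive elimination from the wide-bite-angle dppf complex should outpace β-hydride elimination. The alkylzinc halide does not add to the aldehyde or the ester, and the electron-rich, doubly flanked C–Cl bond of ring A should not be activated.

Step 8
Reactants: 14 4-formyl-3-pentylphenyl 3-chloro-4-methoxy-2-(methoxymethoxy)-6-pentylbenzoate
Product: 15 4-{[3-chloro-4-methoxy-2-(methoxymethoxy)-6-pentylbenzoyl]oxy}-2-pentylbenzoic acid
Conditions: NaClO2, NaH2PO4, 2-methyl-2-butene, t-BuOH/THF/H2O, rt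
Reagents that add atoms: sodium chlorite, [Na+].[O-]Cl=O
Why: Pinnick oxidation under the buffered conditions of step 5. Aryl ester, acetal and aryl chloride are inert to chlorite near pH 4 and the alkene scavenger removes hypochlorous acid.

Step 9
Reactants: 15 4-{[3-chloro-4-methoxy-2-(methoxymethoxy)-6-pentylbenzoyl]oxy}-2-pentylbenzoic acid
Product: 16 4-{[3-chloro-4-methoxy-2-(methoxymethoxy)-6-pentylbenzoyl]oxy}-2-hydroxy-6-pentylbenzoic acid
Conditions: Pd(OAc)2 (10 mol %), KOAc, benzoquinone (1 equiv), O2 (1 atm), DMA, 115 °C
Reagents that add atoms: dioxygen, O=O
Why: KOAc turns 15 into its potassium carboxylate, which binds divalent palladium through one oxygen. Acetate-assisted concerted metalation–deprotonation at C6–H of the benzoic acid ring (numbered C2 in 16) then gives a five-membered palladacycle. O2 oxygenates the aryl–palladium bond, with benzoquinone acting as a π-acidic ligand that is not consumed in the net equation, and protonolysis releases the salicylate and returns divalent palladium. The closest known reaction type is the carboxylate-directed ortho-hydroxylation of benzoic acids, ortho-alkyl ones included, with Pd(OAc)2 under 1 atm of O2. No ring is closed and no stereocenter is formed. The step needs site selectivity for one C–H among three on ring B, one on ring A and the benzylic ones: only C6–H can reach a five-membered palladacycle, the other ortho carbon carries the pentyl group, and the ring A ester carbonyl has both ortho positions occupied. Since no phosphine-bound zerovalent palladium is present in the oxidising medium, the hindered aryl chloride should stay untouched, and the doubly ortho-substituted ester and the acetal should withstand KOAc in DMA.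

Step 10
Reactants: 16 4-{[3-chloro-4-methoxy-2-(methoxymethoxy)-6-pentylbenzoyl]oxy}-2-hydroxy-6-pentylbenzoic acid
Product: 17 4-[(3-chloro-2-hydroxy-4-methoxy-6-pentylbenzoyl)oxy]-2-hydroxy-6-pentylbenzoic acid
Conditions: aq. HCl (3 M), THF, rt → 40 °C
Reagents that add atoms: none
Why: Acid-catalysed acetal hydrolysis: protonation, loss of the phenol (helped by the ortho ester carbonyl) and capture of the oxocarbenium ion by water give formaldehyde and methanol. The doubly ortho-substituted aryl ester should resist dilute acid in a non-nucleophilic solvent, and the temperature is too low for decarboxylation of the salicylic acid.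

## Compound list

1 | 1,3-dimethoxy-5-pentylbenzene (olivetol dimethyl ether) | CCCCCc1cc(OC)cc(OC)c1 | starting material
2 | 2,6-dimethoxy-4-pentylphenyllithium (not isolated) | CCCCCc1cc(OC)c([Li])c(OC)c1 | intermediate
3 | 2-chloro-1,3-dimethoxy-5-pentylbenzene | CCCCCc1cc(OC)c(Cl)c(OC)c1 | intermediate
4 | 2-chloro-4-[chloro(methoxy)methyl]-1,3-dimethoxy-5-pentylbenzene (racemic, not isolated) | CCCCCc1cc(OC)c(Cl)c(OC)c1C(Cl)OC | intermediate
5 | 3-chloro-2,4-dimethoxy-6-pentylbenzaldehyde | CCCCCc1cc(OC)c(Cl)c(OC)c1C=O | intermediate
6 | dichloro(2-chloro-6-formyl-3-methoxy-5-pentylphenoxy)borane (not isolated) | CCCCCc1cc(OC)c(Cl)c(OB(Cl)Cl)c1C=O | intermediate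
7 | 3-chloro-2-hydroxy-4-methoxy-6-pentylbenzaldehyde | CCCCCc1cc(OC)c(Cl)c(O)c1C=O | intermediate
8 | 3-chloro-4-methoxy-2-(methoxymethoxy)-6-pentylbenzaldehyde | CCCCCc1cc(OC)c(Cl)c(OCOC)c1C=O | intermediate
9 | 3-chloro-4-methoxy-2-(methoxymethoxy)-6-pentylbenzoic acid | CCCCCc1cc(OC)c(Cl)c(OCOC)c1C(=O)O | intermediate
10 | 2-bromo-4-hydroxybenzaldehyde | O=Cc1ccc(O)cc1Br | starting material
11 | 3-chloro-4-methoxy-2-(methoxymethoxy)-6-pentylbenzoyl chloride (not isolated) | CCCCCc1cc(OC)c(Cl)c(OCOC)c1C(=O)Cl | intermediate
12 | 3-bromo-4-formylphenyl 3-chloro-4-methoxy-2-(methoxymethoxy)-6-pentylbenzoate | CCCCCc1cc(OC)c(Cl)c(OCOC)c1C(=O)Oc1ccc(C=O)c(Br)c1 | intermediate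
13 | pentylzinc bromide | CCCCC[Zn]Br | starting material
14 | 4-formyl-3-pentylphenyl 3-chloro-4-methoxy-2-(methoxymethoxy)-6-pentylbenzoate | CCCCCc1cc(OC)c(Cl)c(OCOC)c1C(=O)Oc1ccc(C=O)c(CCCCC)c1 | intermediate
15 | 4-{[3-chloro-4-methoxy-2-(methoxymethoxy)-6-pentylbenzoyl]oxy}-2-pentylbenzoic acid | CCCCCc1cc(OC(=O)c2c(CCCCC)cc(OC)c(Cl)c2OCOC)ccc1C(=O)O | intermediate
16 | 4-{[3-chloro-4-methoxy-2-(methoxymethoxy)-6-pentylbenzoyl]oxy}-2-hydroxy-6-pentylbenzoic acid | CCCCCc1cc(OC(=O)c2c(CCCCC)cc(OC)c(Cl)c2OCOC)cc(O)c1C(=O)O | intermediate
17 | 4-[(3-chloro-2-hydroxy-4-methoxy-6-pentylbenzoyl)oxy]-2-hydroxy-6-pentylbenzoic acid (CNP0310773.0) | CCCCCc1cc(OC(=O)c2c(CCCCC)cc(OC)c(Cl)c2O)cc(O)c1C(=O)O | target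

## Step count and least certain steps

Total step count: 10. Longest linear sequence: 10 steps (1 to 17); 10 and 13 enter as bought.

For step 9, the key step, the main risks are these:
- slow palladation, because the ortho pentyl group twists the carboxylate out of the ring plane;
- palladium-promoted protodecarboxylation of the electron-rich 2,6-disubstituted salicylate at 115 °C;
- cleavage of the depside ester by acetate at that temperature;
- competing oxidation of a benzylic C–H with lactone formation.

The fallback gives up the late C–H oxidation and brings the ring B hydroxyl in from the start; it sets out from 9 and returns at 16. Commercial olivetol F1 would be formylated (POCl3, DMF; Vilsmeier–Haack) to 2,4-dihydroxy-6-pentylbenzaldehyde F2. Acid 9 would be converted into 11 as in step 6 and used to acylate F2 (Et3N, CH2Cl2, 0 °C). The C2 hydroxyl of F2 is held in a hydrogen bond to the formyl group, so acylation should go to O4 and give 4-formyl-3-hydroxy-5-pentylphenyl 3-chloro-4-methoxy-2-(methoxymethoxy)-6-pentylbenzoate F3. Pinnick oxidation of F3 (NaClO2, NaH2PO4, 2-methyl-2-butene) would then give 16.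

For step 6, acylation at the doubly ortho-substituted carbonyl may be slow. The acetal may also be lost if its oxygen attacks the acyl chloride with ring closure and loss of chloromethane. The fallback avoids both the acetal and the acyl chloride at this stage; it sets out from 7 and returns at 12. Pinnick oxidation of 7 would give 3-chloro-2-hydroxy-4-methoxy-6-pentylbenzoic acid F4. Trifluoroacetic anhydride in toluene at rt would convert F4 into 3-chloro-2-hydroxy-4-methoxy-6-pentylbenzoic trifluoroacetic anhydride F5 (not isolated), which tolerates the free ortho hydroxyl and acylates 10. The resulting 3-bromo-4-formylphenyl 3-chloro-2-hydroxy-4-methoxy-6-pentylbenzoate F6 would be protected (MOMCl, i-Pr2NEt, CH2Cl2) to give 12.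

For step 7, the risks are reduction of the C–Br bond through β-hydride elimination from the pentylpalladium intermediate, and cleavage of the activated aryl ester by zinc species during prolonged heating. The fallback moves the coupling to the small ring B fragment; it sets out from 10 and returns at 14. Silylation (TBSCl, imidazole, DMF) would give 2-bromo-4-[(tert-butyldimethylsilyl)oxy]benzaldehyde F7. Negishi coupling with 13 (PdCl2(dppf), THF, 50 °C) would give 4-[(tert-butyldimethylsilyl)oxy]-2-pentylbenzaldehyde F8, and TBAF in THF would free 4-hydroxy-2-pentylbenzaldehyde F9. Acylation of F9 with 11, made from 9 as in step 6, would give 14.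

For step 2, the risks are incomplete formylation, because the chlorine deactivates the ring and the site lies next to the pentyl chain, and demethylation by TiCl4. The fallback replaces electrophilic formylation by halogen–metal exchange; it sets out from 3 and returns at 5. Bromination (NBS, MeCN, 0 °C) at one of the two equivalent open positions would give 2-bromo-4-chloro-3,5-dimethoxy-1-pentylbenzene F10. Bromine–lithium exchange (n-BuLi, THF, −78 °C) would give 3-chloro-2,4-dimethoxy-6-pentylphenyllithium F11 (not isolated), whose chlorine is meta to lithium and cannot be eliminated; DMF would then give 5.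

## Further compounds

F1 | step 9 | 5-pentylbenzene-1,3-diol (olivetol, commercial) | CCCCCc1cc(O)cc(O)c1
F2 | step 9 | 2,4-dihydroxy-6-pentylbenzaldehyde | CCCCCc1cc(O)cc(O)c1C=O
F3 | step 9 | 4-formyl-3-hydroxy-5-pentylphenyl 3-chloro-4-methoxy-2-(methoxymethoxy)-6-pentylbenzoate | CCCCCc1cc(OC(=O)c2c(CCCCC)cc(OC)c(Cl)c2OCOC)cc(O)c1C=O
F4 | step 6 | 3-chloro-2-hydroxy-4-methoxy-6-pentylbenzoic acid | CCCCCc1cc(OC)c(Cl)c(O)c1C(=O)O
F5 | step 6 | 3-chloro-2-hydroxy-4-methoxy-6-pentylbenzoic trifluoroacetic anhydride (not isolated) | CCCCCc1cc(OC)c(Cl)c(O)c1C(=O)OC(=O)C(F)(F)F
F6 | step 6 | 3-bromo-4-formylphenyl 3-chloro-2-hydroxy-4-methoxy-6-pentylbenzoate | CCCCCc1cc(OC)c(Cl)c(O)c1C(=O)Oc1ccc(C=O)c(Br)c1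
F7 | step 7 | 2-bromo-4-[(tert-butyldimethylsilyl)oxy]benzaldehyde | CC(C)(C)[Si](C)(C)Oc1ccc(C=O)c(Br)c1
F8 | step 7 | 4-[(tert-butyldimethylsilyl)oxy]-2-pentylbenzaldehyde | CCCCCc1cc(O[Si](C)(C)C(C)(C)C)ccc1C=O
F9 | step 7 | 4-hydroxy-2-pentylbenzaldehyde | CCCCCc1cc(O)ccc1C=O
F10 | step 2 | 2-bromo-4-chloro-3,5-dimethoxy-1-pentylbenzene | CCCCCc1cc(OC)c(Cl)c(OC)c1Br
F11 | step 2 | 3-chloro-2,4-dimethoxy-6-pentylphenyllithium (not isolated) | CCCCCc1cc(OC)c(Cl)c(OC)c1[Li]
A1 | alternative 1 | tert-butyl 4-[(2,4-dihydroxy-6-pentylbenzoyl)oxy]-2-(methoxymethoxy)-6-pentylbenzoate | CCCCCc1cc(OC(=O)c2c(CCCCC)cc(O)cc2O)cc(OCOC)c1C(=O)OC(C)(C)C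
A2 | alternative 1 | tert-butyl 2-(methoxymethoxy)-6-pentyl-4-[(3,5,7-trioxododecanoyl)oxy]benzoate | CCCCCC(=O)CC(=O)CC(=O)CC(=O)Oc1cc(CCCCC)c(C(=O)OC(C)(C)C)c(OCOC)c1
A3 | alternative 2 | benzyl 2-(benzyloxy)-4-[(3-chloro-2,4-dihydroxy-6-pentylbenzoyl)oxy]-6-pentylbenzoate | CCCCCc1cc(OC(=O)c2c(CCCCC)cc(O)c(Cl)c2O)cc(OCc2ccccc2)c1C(=O)OCc1ccccc1
A4 | alternative 2 | benzyl 2-(benzyloxy)-4-[(2,4-dioxo-6-pentylcyclohexane-1-carbonyl)oxy]-6-pentylbenzoate (mixture of stereoisomers) | CCCCCC1CC(=O)CC(=O)C1C(=O)Oc1cc(CCCCC)c(C(=O)OCc2ccccc2)c(OCc2ccccc2)c1
A5 | alternative 3 | tert-butyl 4-{[3-chloro-4-methoxy-2-(methoxymethoxy)-6-pentylbenzoyl]oxy}-2-(methoxymethoxy)-6-pentylbenzoate | CCCCCc1cc(OC(=O)c2c(CCCCC)cc(OC)c(Cl)c2OCOC)cc(OCOC)c1C(=O)OC(C)(C)C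
A6 | alternative 3 | [4-(tert-butoxycarbonyl)-3-(methoxymethoxy)-5-pentylphenyl]boronic acid | CCCCCc1cc(B(O)O)cc(OCOC)c1C(=O)OC(C)(C)C
A7 | alternative 3 | tert-butyl 2-(methoxymethoxy)-6-pentylbenzoate | CCCCCc1cccc(OCOC)c1C(=O)OC(C)(C)C
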